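**Retrosynthetic overview**

- Core numbering: C1 (benzoyl bridgehead), C2 (OMe), C3 (prenyl), C4 (enone C=O), C5 (prenyl bridgehead), C6 (CH2), C7 (side-chain CH), C8 (CMe2), C9 (bridging C=O). Ring A = C1, C8, C7, C6, C5, C9; ring B = C1, C2, C3, C4, C5, C9.
- Feature: C6 is the only CH2 of ring A and lies between C5 (α to both the C9 ketone and the C4 acyl carbon) and the allylic stereocentre C7. C6 can therefore be a formaldehyde carbon that joins a β-keto ester (C4, C5, C9) to an allylsilane (C7).
- Ring A first: C5–C6, C6–C7 and C5–prenyl are made in one pot from keto ester 5, formaldehyde and prenyl bromide, which sets C7 and C5. The vinyl group is then grown into the (E)-4-silyloxy-3-methylbut-2-enyl chain.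
- Ring B second: C1–C2 by C-acylation, then C3–C4 by Dieckmann closure onto the C5 ester. The closure is run on a diketone whose acidic C1–H is masked by phenylthio, because a C1 enolate is planar and cannot become a bridgehead.
- End: desulfurisation, O-methylation at O2, bridgehead benzoylation at C1, silyl ether to acetate.

Key step: step 3

Assumption: the sense of induction of the copper–bis(oxazoline) complex in step 3 cannot be predicted with confidence; the (S,S)-ligand is written, and its antipode is used instead if the mirror-image series results.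

**Route**

Step 1
Reactants: 1 methyl 3,3-dimethylpent-4-enoate; 2 allyltrimethylsilane
Product: 3 methyl (E)-3,3-dimethyl-6-(trimethylsilyl)hex-4-enoate
Conditions: second-generation Hoveyda–Grubbs catalyst (3 mol%), 2 (4 equiv), CH2Cl2, 40 °C
Reagents that add atoms: none
Why: Olefin cross-metathesis in which the vinyl group on the quaternary carbon of 1 does not homodimerise, so an excess of the fast-reacting allylsilane should give the cross product as the E alkene with loss of ethene.

Step 2
Reactants: 3 methyl (E)-3,3-dimethyl-6-(trimethylsilyl)hex-4-enoate; 4 methyl acetate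
Product: 5 methyl (E)-5,5-dimethyl-3-oxo-8-(trimethylsilyl)oct-6-enoate
Conditions: LiN(i-Pr)2 (3.2 equiv), 4 (3 equiv), THF, −78 °C; then 3, −78 → −30 °C; AcOH
Reagents that add atoms: none
Why: Crossed Claisen condensation in which the excess lithium enolate of methyl acetate adds to the ester of 3 and the β-keto ester is held as its enolate until the acidic quench, the allylsilane being inert to amide bases.

Step 3
Reactants: 5 methyl (E)-5,5-dimethyl-3-oxo-8-(trimethylsilyl)oct-6-enoate; 6 formaldehyde; 7 prenyl bromide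
Product: 10 methyl (1R,5R)-4,4-dimethyl-1-(3-methylbut-2-en-1-yl)-2-oxo-5-vinylcyclohexane-1-carboxylate, via 2-methylene keto ester 8 (not isolated), via cyclised keto ester 9 (not isolated)
Conditions: (CH2O)n (2 equiv), Cu(OTf)2 (10 mol%), 2,2′-(propane-2,2-diyl)bis[(4S)-4-tert-butyl-4,5-dihydrooxazole] (11 mol%), CH2Cl2 (0.02 M), 0 °C → rt; then 7 (1.5 equiv), Cs2CO3 (2 equiv), MeCN, 0 °C → rt
Reagents that add atoms: none
Why: Proposed new method: the copper-bound enolate of 5 should condense with formaldehyde to the 2-methylene keto ester 8, which stays chelated to divalent copper through both carbonyl oxygens and is thereby a strong acceptor at its CH2 carbon (C6); the γ-carbon of the tethered allylsilane (C7) adds to C6, the β-silyl cation loses Me3Si to leave the vinyl group, and the enolate of 9 is C-alkylated at C5 by prenyl bromide once Cs2CO3 is added. The closest known reactions are the Lewis-acid-mediated domino Knoevenagel–allylsilane (Hosomi–Sakurai) cyclisations of alkylidene 1,3-dicarbonyl compounds and the Cu(OTf)2–bis(oxazoline) Michael additions to alkylidene malonates, whereas a formaldehyde-derived acceptor on this tether and the enantioselective variant are not known. Ring A (C1, C8, C7, C6, C5, C9) closes in a 6-endo-trig mode at the acceptor (exo with respect to the allylsilane double bond) through a chair transition state with the CH2SiMe3 group pseudo-equatorial. C7 is set by the chiral copper complex, whose tert-butyl groups shield one face of the planar chelate so that the tether folds over the other, and C5 is set by the substrate, the prenyl group entering axially on the enolate face opposite to the equatorial C7 vinyl group and leaving the ester cis to it. The step needs the intramolecular addition to outrun Michael addition of a second molecule of 5 to 8, which the unhindered CH2 acceptor, the gem-dimethyl effect and the dilution should secure, and it needs C- rather than O-prenylation, which the soft allylic bromide favours.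

Step 4
Reactants: 10 methyl (1R,5R)-4,4-dimethyl-1-(3-methylbut-2-en-1-yl)-2-oxo-5-vinylcyclohexane-1-carboxylate
Product: 12 methyl (1R,5R)-5-(2-hydroxyethyl)-4,4-dimethyl-1-(3-methylbut-2-en-1-yl)-2-oxocyclohexane-1-carboxylate, via B-alkyl-9-borabicyclononane adduct 11 (not isolated)
Conditions: 9-BBN (1.3 equiv), THF, 0 °C → rt; then NaBO3·4H2O, H2O, rt
Reagents that add atoms: 9-borabicyclo[3.3.1]nonane, B1C2CCCC1CCC2 (boron unit of 11 only); sodium perborate tetrahydrate, O.O.O.O.[Na+].[O-]OB=O (hydroxyl oxygen)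
Why: Anti-Markovnikov hydroboration–oxidation in which 9-BBN adds to the monosubstituted vinyl group much faster than to the trisubstituted prenyl alkene or the hindered ketone, and perborate oxidises the borane without the hydroxide that would cleave the non-enolisable β-keto ester.

Step 5
Reactants: 12 methyl (1R,5R)-5-(2-hydroxyethyl)-4,4-dimethyl-1-(3-methylbut-2-en-1-yl)-2-oxocyclohexane-1-carboxylate
Product: 13 methyl (1R,5R)-4,4-dimethyl-1-(3-methylbut-2-en-1-yl)-2-oxo-5-(2-oxoethyl)cyclohexane-1-carboxylate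
Conditions: Dess–Martin periodinane, CH2Cl2, 0 °C → rt
Reagents that add atoms: none
Why: Dess–Martin oxidation of the primary alcohol to the aldehyde under neutral conditions that leave the keto ester and the prenyl alkene untouched.

Step 6
Reactants: 13 methyl (1R,5R)-4,4-dimethyl-1-(3-methylbut-2-en-1-yl)-2-oxo-5-(2-oxoethyl)cyclohexane-1-carboxylate
Product: 14 methyl (1R,5S)-4,4-dimethyl-5-[(E)-3-methyl-4-oxobut-2-en-1-yl]-1-(3-methylbut-2-en-1-yl)-2-oxocyclohexane-1-carboxylate
Conditions: Ph3P=C(CH3)CHO (1.5 equiv), toluene, 80 °C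
Reagents that add atoms: 2-(triphenylphosphoranylidene)propanal, CC(C=O)=P(c1ccccc1)(c1ccccc1)c1ccccc1
Why: Wittig reaction of a stabilised ylide, which should react only with the aldehyde and give the (E)-2-methyl enal with the formyl group trans to the chain.

Step 7
Reactants: 14 methyl (1R,5S)-4,4-dimethyl-5-[(E)-3-methyl-4-oxobut-2-en-1-yl]-1-(3-methylbut-2-en-1-yl)-2-oxocyclohexane-1-carboxylate
Product: 15 methyl (1R,5S)-5-[(E)-4-hydroxy-3-methylbut-2-en-1-yl]-4,4-dimethyl-1-(3-methylbut-2-en-1-yl)-2-oxocyclohexane-1-carboxylate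
Conditions: NaBH4, CeCl3·7H2O, MeOH, −78 °C
Reagents that add atoms: none
Why: Luche 1,2-reduction in which the conjugated aldehyde should be reduced at −78 °C faster than the ring ketone, which is flanked by a quaternary carbon, while the ester is inert.

Step 8
Reactants: 15 methyl (1R,5S)-5-[(E)-4-hydroxy-3-methylbut-2-en-1-yl]-4,4-dimethyl-1-(3-methylbut-2-en-1-yl)-2-oxocyclohexane-1-carboxylate
Product: 16 methyl (1R,5S)-5-[(E)-4-(tert-butyldiphenylsilyloxy)-3-methylbut-2-en-1-yl]-4,4-dimethyl-1-(3-methylbut-2-en-1-yl)-2-oxocyclohexane-1-carboxylate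
Conditions: TBDPSCl, imidazole, CH2Cl2, rt
Reagents that add atoms: tert-butyl(chloro)diphenylsilane, CC(C)(C)[Si](Cl)(c1ccccc1)c1ccccc1
Why: Silylation of the primary allylic alcohol as a robust ether, because an acetate would not survive the enolate chemistry that follows.

Step 9
Reactants: 17 5-methylhex-4-enoic acid
Product: 18 5-methylhex-4-enoyl chloride
Conditions: (COCl)2, DMF (cat.), CH2Cl2, 0 °C → rt
Reagents that add atoms: oxalyl chloride, ClC(=O)C(=O)Cl
Why: Standard conversion of a carboxylic acid into its chloride through the Vilsmeier-type intermediate formed from oxalyl chloride and DMF.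

Step 10
Reactants: 16 methyl (1R,5S)-5-[(E)-4-(tert-butyldiphenylsilyloxy)-3-methylbut-2-en-1-yl]-4,4-dimethyl-1-(3-methylbut-2-en-1-yl)-2-oxocyclohexane-1-carboxylate; 18 5-methylhex-4-enoyl chloride
Product: 19 the 1,3-diketone formed from 16 by attaching a 5-methylhex-4-enoyl group to ring carbon C3 (core C1), as enol and C3 epimers
Conditions: MgBr2·OEt2 (2.5 equiv), i-Pr2NEt (3 equiv), 18 (1.3 equiv), CH2Cl2, 0 °C → rt
Reagents that add atoms: none
Why: C-acylation by soft enolisation, in which magnesium chelation of the keto ester acidifies the only enolisable position (the ring CH2 beside the gem-dimethyl carbon, core C1) and the magnesium enolate is acylated on carbon to give the 1,3-diketone as its chelate.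

Step 11
Reactants: 19 the 1,3-diketone with the 5-methylhex-4-enoyl group at core C1
Product: 20 the 2-acyl-2-(phenylthio) ketone formed from 19 by sulfenylation at core C1, phenylthio trans and acyl cis to the ester
Conditions: N-(phenylthio)phthalimide (1.2 equiv), Et3N, CH2Cl2, 0 °C → rt
Reagents that add atoms: N-(phenylthio)phthalimide, O=C1N(Sc2ccccc2)C(=O)c2ccccc12
Why: Electrophilic α-sulfenylation of the 1,3-diketone, in which sulfur should enter the planar enolate at C1 on the face opposite to the C7 side chain, as carbon electrophiles do in such 2-acylcyclohexanones, so that the acyl group stays cis to the ester and the acidic C1–H, whose enolate would hold C1 planar and remove the driving force of the ring closure, is masked.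

Step 12
Reactants: 20 the 2-acyl-2-(phenylthio) ketone
Product: 21 2-hydroxy-8,8-dimethyl-3,5-bis(3-methylbut-2-enyl)-1-(phenylthio)-7-[(E)-4-(tert-butyldiphenylsilyloxy)-3-methylbut-2-enyl]bicyclo[3.3.1]non-2-ene-4,9-dione (core numbering, enol of the 2,4,9-trione, C7 chain cis to the C2–C4 bridge)
Conditions: KOt-Bu (2.5 equiv), THF, 0 °C → rt; then 1 M HCl
Reagents that add atoms: none
Why: Intramolecular Claisen (Dieckmann) condensation in which, with both α-carbons of the ring ketone quaternary, the only enolate is that at C3 of the acyl chain, which attacks the cis-disposed ester to form the C3–C4 bond and close the six-membered ring B (C1, C2, C3, C4, C5, C9), driven by deprotonation of the vinylogous acid formed.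

Step 13
Reactants: 21 the 1-(phenylthio) trione enol
Product: 22 2-hydroxy-8,8-dimethyl-3,5-bis(3-methylbut-2-enyl)-7-[(E)-4-(tert-butyldiphenylsilyloxy)-3-methylbut-2-enyl]bicyclo[3.3.1]non-2-ene-4,9-dione (core numbering, C1–H)
Conditions: Bu3SnH (2 equiv), AIBN (0.2 equiv), toluene, 90 °C
Reagents that add atoms: none
Why: Radical-chain desulfurisation in which the stannyl radical cleaves the C–S bond beside the carbonyl groups and the bridgehead radical, which can take up hydrogen only on its exo face and has no geometrically accessible alkene to cyclise onto, abstracts hydrogen from Bu3SnH.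

Step 14
Reactants: 22 the C1–H trione enol
Product: 23 2-methoxy-8,8-dimethyl-3,5-bis(3-methylbut-2-enyl)-7-[(E)-4-(tert-butyldiphenylsilyloxy)-3-methylbut-2-enyl]bicyclo[3.3.1]non-2-ene-4,9-dione (core numbering)
Conditions: TMSCHN2, MeOH–toluene (1:4), 0 °C
Reagents that add atoms: (trimethylsilyl)diazomethane, C[Si](C)(C)C=[N+]=[N-]
Why: O-methylation of the vinylogous acid by a diazoalkane, in which the new methoxy group must point towards a bridgehead because C3 is substituted and should therefore go to O2, beside the C1–H, and not to O4, beside the CH2 of the C5 prenyl group.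

Step 15
Reactants: 23 the 2-methoxy enone with C1–H
Product: 24 1-benzoyl-2-methoxy-8,8-dimethyl-3,5-bis(3-methylbut-2-enyl)-7-[(E)-4-(tert-butyldiphenylsilyloxy)-3-methylbut-2-enyl]bicyclo[3.3.1]non-2-ene-4,9-dione (core numbering, configuration as in 26)
Conditions: LiTMP (lithium 2,2,6,6-tetramethylpiperidide, 1.5 equiv), THF, −78 → −40 °C; then PhCOCl (2 equiv), −78 → 0 °C
Reagents that add atoms: benzoyl chloride, O=C(Cl)c1ccccc1
Why: Bridgehead metalation–acylation in which the C1–H, α to the C9 ketone and vinylogously activated through C2=C3–C4=O, is the only acidic proton left for the hindered amide, and the bridgehead lithium species can be acylated only on carbon from the exo side, which keeps the C1 configuration.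

Step 16
Reactants: 24 the 1-benzoyl silyl ether
Product: 25 1-benzoyl-7-[(E)-4-hydroxy-3-methylbut-2-enyl]-2-methoxy-8,8-dimethyl-3,5-bis(3-methylbut-2-enyl)bicyclo[3.3.1]non-2-ene-4,9-dione (core numbering)
Conditions: HF·pyridine, pyridine, THF, 0 °C → rt
Reagents that add atoms: none
Why: Fluoride cleavage of the silyl ether under buffered acidic conditions, which avoid basic fluoride sources that could cleave the bridgehead 1,3-dicarbonyl unit by retro-Claisen reaction.

Step 17
Reactants: 25 the primary allylic alcohol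
Product: 26 (1R,5S,7S)-7-[(E)-4-acetoxy-3-methylbut-2-en-1-yl]-1-benzoyl-2-methoxy-8,8-dimethyl-3,5-bis(3-methylbut-2-en-1-yl)bicyclo[3.3.1]non-2-ene-4,9-dione (core numbering), CNP0256662.1
Conditions: Ac2O, pyridine, DMAP (cat.), CH2Cl2, 0 °C → rt
Reagents that add atoms: acetic anhydride, CC(=O)OC(C)=O
Why: DMAP-catalysed acetylation of the primary allylic alcohol, which leaves the ketones and the enol ether untouched.

**Compound list**

The spatial arrangement at the two ring stereocentres set in step 3 is the same in every compound from 9 to 26; where the descriptor at cyclohexane C5 changes (R in 9, 10, 12, 13; S in 11, 14–16) this comes from the priority rules only.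

1 | methyl 3,3-dimethylpent-4-enoate | COC(=O)CC(C)(C)C=C | starting material
2 | allyltrimethylsilane | C=CC[Si](C)(C)C | starting material
3 | methyl (E)-3,3-dimethyl-6-(trimethylsilyl)hex-4-enoate | COC(=O)CC(C)(C)/C=C/C[Si](C)(C)C | intermediate
4 | methyl acetate | COC(C)=O | starting material
5 | methyl (E)-5,5-dimethyl-3-oxo-8-(trimethylsilyl)oct-6-enoate | COC(=O)CC(=O)CC(C)(C)/C=C/C[Si](C)(C)C | intermediate
6 | formaldehyde (used as paraformaldehyde) | C=O | starting material
7 | prenyl bromide (1-bromo-3-methylbut-2-ene) | CC(C)=CCBr | starting material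
8 | methyl (E)-5,5-dimethyl-2-methylidene-3-oxo-8-(trimethylsilyl)oct-6-enoate | COC(=O)C(=C)C(=O)CC(C)(C)/C=C/C[Si](C)(C)C | intermediate (not isolated)
9 | methyl (5R)-4,4-dimethyl-2-oxo-5-vinylcyclohexane-1-carboxylate (present as its enolate, C1 not yet fixed) | COC(=O)C1C[C@H](C=C)C(C)(C)CC1=O | intermediate (not isolated)
10 | methyl (1R,5R)-4,4-dimethyl-1-(3-methylbut-2-en-1-yl)-2-oxo-5-vinylcyclohexane-1-carboxylate (ester cis to vinyl) | COC(=O)[C@]1(CC=C(C)C)C[C@H](C=C)C(C)(C)CC1=O | intermediate
11 | methyl (1R,5S)-5-[2-(9-borabicyclo[3.3.1]nonan-9-yl)ethyl]-4,4-dimethyl-1-(3-methylbut-2-en-1-yl)-2-oxocyclohexane-1-carboxylate | COC(=O)[C@]1(CC=C(C)C)C[C@H](CCB2C3CCCC2CCC3)C(C)(C)CC1=O | intermediate (not isolated)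
12 | methyl (1R,5R)-5-(2-hydroxyethyl)-4,4-dimethyl-1-(3-methylbut-2-en-1-yl)-2-oxocyclohexane-1-carboxylate | COC(=O)[C@]1(CC=C(C)C)C[C@H](CCO)C(C)(C)CC1=O | intermediate
13 | methyl (1R,5R)-4,4-dimethyl-1-(3-methylbut-2-en-1-yl)-2-oxo-5-(2-oxoethyl)cyclohexane-1-carboxylate | COC(=O)[C@]1(CC=C(C)C)C[C@H](CC=O)C(C)(C)CC1=O | intermediate
14 | methyl (1R,5S)-4,4-dimethyl-5-[(E)-3-methyl-4-oxobut-2-en-1-yl]-1-(3-methylbut-2-en-1-yl)-2-oxocyclohexane-1-carboxylate | COC(=O)[C@]1(CC=C(C)C)C[C@H](C/C=C(\C)C=O)C(C)(C)CC1=O | intermediate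
15 | methyl (1R,5S)-5-[(E)-4-hydroxy-3-methylbut-2-en-1-yl]-4,4-dimethyl-1-(3-methylbut-2-en-1-yl)-2-oxocyclohexane-1-carboxylate | COC(=O)[C@]1(CC=C(C)C)C[C@H](C/C=C(\C)CO)C(C)(C)CC1=O | intermediate
16 | methyl (1R,5S)-5-[(E)-4-(tert-butyldiphenylsilyloxy)-3-methylbut-2-en-1-yl]-4,4-dimethyl-1-(3-methylbut-2-en-1-yl)-2-oxocyclohexane-1-carboxylate | COC(=O)[C@]1(CC=C(C)C)C[C@H](C/C=C(\C)CO[Si](c2ccccc2)(c2ccccc2)C(C)(C)C)C(C)(C)CC1=O | intermediate
17 | 5-methylhex-4-enoic acid | CC(C)=CCCC(=O)O | starting material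
18 | 5-methylhex-4-enoyl chloride | CC(C)=CCCC(=O)Cl | intermediate
19 | 16 carrying a 5-methylhex-4-enoyl group at ring carbon C3 (core C1); enol and C3 epimers | COC(=O)[C@]1(CC=C(C)C)C[C@H](C/C=C(\C)CO[Si](c2ccccc2)(c2ccccc2)C(C)(C)C)C(C)(C)C(C(=O)CCC=C(C)C)C1=O | intermediate
20 | 19 with a phenylthio group at the same carbon, trans to the ester (acyl cis to the ester) | COC(=O)[C@]1(CC=C(C)C)C[C@H](C/C=C(\C)CO[Si](c2ccccc2)(c2ccccc2)C(C)(C)C)C(C)(C)[C@@](C(=O)CCC=C(C)C)(Sc2ccccc2)C1=O | intermediate
21 | 2-hydroxy-8,8-dimethyl-3,5-bis(3-methylbut-2-enyl)-1-(phenylthio)-7-[(E)-4-(tert-butyldiphenylsilyloxy)-3-methylbut-2-enyl]bicyclo[3.3.1]non-2-ene-4,9-dione (core numbering; C7 chain cis to the C2–C4 bridge) | OC1=C(CC=C(C)C)C(=O)[C@]2(CC=C(C)C)C[C@H](C/C=C(\C)CO[Si](c3ccccc3)(c3ccccc3)C(C)(C)C)C(C)(C)[C@@]1(Sc1ccccc1)C2=O | intermediate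
22 | 2-hydroxy-8,8-dimethyl-3,5-bis(3-methylbut-2-enyl)-7-[(E)-4-(tert-butyldiphenylsilyloxy)-3-methylbut-2-enyl]bicyclo[3.3.1]non-2-ene-4,9-dione (core numbering; C1–H) | OC1=C(CC=C(C)C)C(=O)[C@]2(CC=C(C)C)C[C@H](C/C=C(\C)CO[Si](c3ccccc3)(c3ccccc3)C(C)(C)C)C(C)(C)[C@H]1C2=O | intermediate
23 | 2-methoxy analogue of 22 (methyl enol ether at O2) | COC1=C(CC=C(C)C)C(=O)[C@]2(CC=C(C)C)C[C@H](C/C=C(\C)CO[Si](c3ccccc3)(c3ccccc3)C(C)(C)C)C(C)(C)[C@H]1C2=O | intermediate
24 | 1-benzoyl-2-methoxy-8,8-dimethyl-3,5-bis(3-methylbut-2-enyl)-7-[(E)-4-(tert-butyldiphenylsilyloxy)-3-methylbut-2-enyl]bicyclo[3.3.1]non-2-ene-4,9-dione (core numbering) | COC1=C(CC=C(C)C)C(=O)[C@]2(CC=C(C)C)C[C@H](C/C=C(\C)CO[Si](c3ccccc3)(c3ccccc3)C(C)(C)C)C(C)(C)[C@@]1(C(=O)c1ccccc1)C2=O | intermediate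
25 | 1-benzoyl-7-[(E)-4-hydroxy-3-methylbut-2-enyl]-2-methoxy-8,8-dimethyl-3,5-bis(3-methylbut-2-enyl)bicyclo[3.3.1]non-2-ene-4,9-dione (core numbering) | COC1=C(CC=C(C)C)C(=O)[C@]2(CC=C(C)C)C[C@H](C/C=C(\C)CO)C(C)(C)[C@@]1(C(=O)c1ccccc1)C2=O | intermediate
26 | (1R,5S,7S)-7-[(E)-4-acetoxy-3-methylbut-2-en-1-yl]-1-benzoyl-2-methoxy-8,8-dimethyl-3,5-bis(3-methylbut-2-en-1-yl)bicyclo[3.3.1]non-2-ene-4,9-dione (core numbering) | COC1=C(CC=C(C)C)C(=O)[C@]2(CC=C(C)C)C[C@H](C/C=C(\C)COC(C)=O)C(C)(C)[C@@]1(C(=O)c1ccccc1)C2=O | target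

**Step count and risks**

Total step count: 17. Longest linear sequence: 16 steps (steps 1–8 and 10–17; step 9 is a one-step branch).

Steps most likely to fail:

1. Step 3 (the proposed new method).
   - What may go wrong: the methylene keto ester 8 may be consumed by Michael addition of a second molecule of 5, or by oligomerisation, before the allylsilane closes. The allylsilane may be protodesilylated by the acid set free or may add to formaldehyde directly. The chiral complex, bound at the dicarbonyl end, may discriminate poorly between the two folding modes of the tether, and prenylation may partly occur on oxygen.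
   - Fallback with known chemistry, from 5 back to 10: a Mannich reaction of 5 with dimethyl(methylene)ammonium iodide gives methyl 2-[(dimethylamino)methyl]-5,5-dimethyl-3-oxo-8-(trimethylsilyl)oct-6-enoate F1. TiCl4 in CH2Cl2 at −78 °C eliminates dimethylamine to 8 in situ and promotes the known Lewis-acid-mediated intramolecular Hosomi–Sakurai addition to an alkylidene 1,3-dicarbonyl compound. This gives 9 as the racemate, that is together with methyl (5S)-4,4-dimethyl-2-oxo-5-vinylcyclohexane-1-carboxylate F2. Alkylation with 7 and K2CO3 in acetone then gives 10 together with its enantiomer methyl (1S,5S)-4,4-dimethyl-1-(3-methylbut-2-en-1-yl)-2-oxo-5-vinylcyclohexane-1-carboxylate F3. Preparative chromatography on a chiral stationary phase delivers 10, where the route is rejoined.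

2. Step 15.
   - What may go wrong: removal of the bridgehead proton beside the gem-dimethyl carbon may be too slow, because the anion gains little conjugation, so that the amide is consumed by benzoyl chloride or attacks elsewhere. The crowded bridgehead lithium species may also fail to be acylated.
   - Fallback without deprotonation, from 21 back to 24: O-methylation of 21 as in step 14 gives 2-methoxy-8,8-dimethyl-3,5-bis(3-methylbut-2-enyl)-1-(phenylthio)-7-[(E)-4-(tert-butyldiphenylsilyloxy)-3-methylbut-2-enyl]bicyclo[3.3.1]non-2-ene-4,9-dione F4, purified by chromatography since the sulfur substituent may erode the regioselectivity. One equivalent of mCPBA at −78 °C oxidises sulfur to the corresponding 1-(phenylsulfinyl) compound F5. Sulfoxide–magnesium exchange with i-PrMgCl in THF at −78 °C generates the bridgehead magnesium species, which is trapped with benzaldehyde as the 1-[hydroxy(phenyl)methyl] carbinol F6. Dess–Martin oxidation of the carbinol gives 24, where the route is rejoined.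

3. Step 12.
   - What may go wrong: the alkoxide may add to a ketone of the non-enolisable 2-acyl-2-(phenylthio) ketone and cleave it (retro-Claisen), or the sulfenyl group may be transferred to the C3 carbanion, before the ring closes. Closure also fails if step 11 delivered sulfur to the wrong face.
   - Fallback that uses the benzoyl group itself as the quaternising substituent, from 19 back to 24: C-benzoylation of 19 with benzoyl chloride, MgCl2 and pyridine in CH2Cl2 gives methyl 3-benzoyl-5-[(E)-4-(tert-butyldiphenylsilyloxy)-3-methylbut-2-enyl]-4,4-dimethyl-1-(3-methylbut-2-enyl)-3-(5-methylhex-4-enoyl)-2-oxocyclohexane-1-carboxylate F7, with benzoyl trans to the ester for the same reason as sulfur. KOt-Bu in THF closes ring B to 1-benzoyl-2-hydroxy-8,8-dimethyl-3,5-bis(3-methylbut-2-enyl)-7-[(E)-4-(tert-butyldiphenylsilyloxy)-3-methylbut-2-enyl]bicyclo[3.3.1]non-2-ene-4,9-dione F8. (Trimethylsilyl)diazomethane then gives 24 together with its regioisomer 1-benzoyl-4-methoxy-8,8-dimethyl-3,5-bis(3-methylbut-2-enyl)-7-[(E)-4-(tert-butyldiphenylsilyloxy)-3-methylbut-2-enyl]bicyclo[3.3.1]non-3-ene-2,9-dione F9, which is separated by chromatography. The route is rejoined at 24. This path avoids sulfur and the bridgehead metalation but gives up the regiocontrol of the O-methylation.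

**Further compounds**

F1 | step 3 | methyl 2-[(dimethylamino)methyl]-5,5-dimethyl-3-oxo-8-(trimethylsilyl)oct-6-enoate | COC(=O)C(CN(C)C)C(=O)CC(C)(C)/C=C/C[Si](C)(C)C
F2 | step 3 | methyl (5S)-4,4-dimethyl-2-oxo-5-vinylcyclohexane-1-carboxylate | COC(=O)C1C[C@@H](C=C)C(C)(C)CC1=O
F3 | step 3 | methyl (1S,5S)-4,4-dimethyl-1-(3-methylbut-2-en-1-yl)-2-oxo-5-vinylcyclohexane-1-carboxylate | COC(=O)[C@@]1(CC=C(C)C)C[C@@H](C=C)C(C)(C)CC1=O
F4 | step 15 | 2-methoxy-8,8-dimethyl-3,5-bis(3-methylbut-2-enyl)-1-(phenylthio)-7-[(E)-4-(tert-butyldiphenylsilyloxy)-3-methylbut-2-enyl]bicyclo[3.3.1]non-2-ene-4,9-dione | COC1=C(CC=C(C)C)C(=O)[C@]2(CC=C(C)C)C[C@H](C/C=C(\C)CO[Si](c3ccccc3)(c3ccccc3)C(C)(C)C)C(C)(C)[C@@]1(Sc1ccccc1)C2=O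
F5 | step 15 | 1-(phenylsulfinyl) analogue of F4 | COC1=C(CC=C(C)C)C(=O)[C@]2(CC=C(C)C)C[C@H](C/C=C(\C)CO[Si](c3ccccc3)(c3ccccc3)C(C)(C)C)C(C)(C)[C@@]1(S(=O)c1ccccc1)C2=O
F6 | step 15 | 1-[hydroxy(phenyl)methyl] carbinol corresponding to 24 | COC1=C(CC=C(C)C)C(=O)[C@]2(CC=C(C)C)C[C@H](C/C=C(\C)CO[Si](c3ccccc3)(c3ccccc3)C(C)(C)C)C(C)(C)[C@@]1(C(O)c1ccccc1)C2=O
F7 | step 12 | methyl 3-benzoyl-5-[(E)-4-(tert-butyldiphenylsilyloxy)-3-methylbut-2-enyl]-4,4-dimethyl-1-(3-methylbut-2-enyl)-3-(5-methylhex-4-enoyl)-2-oxocyclohexane-1-carboxylate | COC(=O)[C@]1(CC=C(C)C)C[C@H](C/C=C(\C)CO[Si](c2ccccc2)(c2ccccc2)C(C)(C)C)C(C)(C)[C@@](C(=O)CCC=C(C)C)(C(=O)c2ccccc2)C1=O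
F8 | step 12 | 1-benzoyl-2-hydroxy-8,8-dimethyl-3,5-bis(3-methylbut-2-enyl)-7-[(E)-4-(tert-butyldiphenylsilyloxy)-3-methylbut-2-enyl]bicyclo[3.3.1]non-2-ene-4,9-dione | OC1=C(CC=C(C)C)C(=O)[C@]2(CC=C(C)C)C[C@H](C/C=C(\C)CO[Si](c3ccccc3)(c3ccccc3)C(C)(C)C)C(C)(C)[C@@]1(C(=O)c1ccccc1)C2=O
F9 | step 12 | 1-benzoyl-4-methoxy-8,8-dimethyl-3,5-bis(3-methylbut-2-enyl)-7-[(E)-4-(tert-butyldiphenylsilyloxy)-3-methylbut-2-enyl]bicyclo[3.3.1]non-3-ene-2,9-dione | O=C1C(CC=C(C)C)=C(OC)[C@]2(CC=C(C)C)C[C@H](C/C=C(\C)CO[Si](c3ccccc3)(c3ccccc3)C(C)(C)C)C(C)(C)[C@@]1(C(=O)c1ccccc1)C2=O
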